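**Retrosynthetic overview**

1. The last ring is the cyclopentane of the cis-hydroazulene. It is closed between the methyl-bearing quaternary carbon (azulene C-1) and the ring-fusion CH (C-8a). The enabling feature is the allylic array CH2=C(C-8, seven-membered ring)–CH(C-8a) beside a quaternary C–CH3: it maps onto an allyl sulfone radical acceptor and a 1,1-disubstituted alkene as tertiary-radical precursor.
2. Diene 27 comes from a B-alkyl Suzuki union of cycloheptenylmethyl sulfone 25 (one stereocentre) with the bicyclic 2-iodoalkene 15, which carries all five stereocentres of the 2,7-dioxabicyclo[3.2.1]octanone.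
3. 15 comes from lactone 1. The lactone template sets the two oxygenated carbons and the bridge carbon. Conjugate addition gives a regiodefined enol silane whose ozonolysis delivers one aldehyde and one acid.
4. 25 comes from 3-methylcyclohexenone by ring expansion and asymmetric conjugate vinylation with enolate trapping.
5. Ring order: δ-lactone (acylal) ring in step 8, tetrahydrofuran ring in step 9, cycloheptene separately in step 13, cyclopentane last in step 18.

Key step: step 18

Remark on the chemistry: the acetal carbon of 12 and 13 forms as an anomeric mixture (reset in step 9) and is drawn without configuration; 18 and 19 are racemic (their stereocentres are removed in step 13).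

**Step 1**
Reactants: 1 (1R,5S)-2-oxabicyclo[3.3.0]oct-6-en-3-one
Product: 3 exo-4-hydroxy lactone, via lithium enolate 2 (not isolated)
Conditions: LiN(iPr)2, THF, −78 °C; then 2-(phenylsulfonyl)-3-phenyloxaziridine, −78 °C; H2O
Reagents that add atoms: 2-(phenylsulfonyl)-3-phenyloxaziridine, O=S(=O)(N1OC1c1ccccc1)c1ccccc1
Why: Enolate oxidation with an N-sulfonyloxaziridine; the cis-fused bicycle exposes only its convex face, so the hydroxyl should enter exo (cis to H-5), setting the carbinol carbon that later bears the methyl ester.

**Step 2**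
Reactants: 3 exo-4-hydroxy lactone
Product: 4 silyl ether of 3
Conditions: TBSOTf, 2,6-lutidine, CH2Cl2, 0 °C
Reagents that add atoms: tert-butyldimethylsilyl trifluoromethanesulfonate, CC(C)(C)[Si](C)(C)OS(=O)(=O)C(F)(F)F
Why: O-Silylation under non-basic conditions protects the hydroxyl that must stay free of acyl groups until the tetrahydrofuran closure.

**Step 3**
Reactants: 4 silyl ether
Product: 5 exo-8-hydroxy lactone
Conditions: SeO2 (0.5 equiv), t-BuOOH, CH2Cl2, rt
Reagents that add atoms: selenium dioxide, O=[Se]=O; tert-butyl hydroperoxide, CC(C)(C)OO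
Why: Selenium dioxide allylic oxidation (ene reaction, then [2,3]-sigmatropic shift, no net alkene shift) should hydroxylate the only allylic CH2 from the convex face; the new carbinol configuration is irrelevant because it is oxidised in step 5.

**Step 4**
Reactants: 5 exo-8-hydroxy lactone
Product: 7 cyclopentenediol methyl ester, via lithium carboxylate 6 (not isolated)
Conditions: LiOH, THF/H2O, 0 °C; evaporate; then MeI, DMF, rt
Reagents that add atoms: lithium hydroxide, [Li+].[OH-]; iodomethane, CI
Why: Saponification of the γ-lactone and SN2 O-methylation of the carboxylate open the template without acid, so relactonisation should be avoided and no stereocentre is touched.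

**Step 5**
Reactants: 7 cyclopentenediol methyl ester
Product: 8 α′-hydroxy cyclopentenone
Conditions: MnO2, CH2Cl2, rt
Reagents that add atoms: none
Why: Chemoselective MnO2 oxidation of the allylic alcohol in the presence of the homoallylic one gives the enone whose β-carbon is the future bridge carbon.

**Step 6**
Reactants: 8 α′-hydroxy cyclopentenone
Product: 9 α′-acetoxy cyclopentenone
Conditions: Ac2O, pyridine, 4-(dimethylamino)pyridine (cat.), CH2Cl2, 0 °C
Reagents that add atoms: acetic anhydride, CC(=O)OC(C)=O
Why: Acetylation by nucleophilic catalysis installs the acetate kept in the target and blocks relactonisation.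

**Step 7**
Reactants: 9 α′-acetoxy cyclopentenone
Product: 10 enol silane bearing the 1-silylvinyl group
Conditions: CH2=C(SiMe3)MgBr, CuBr·SMe2 (10 mol%), Me3SiCl, THF, −78 °C
Reagents that add atoms: [1-(trimethylsilyl)vinyl]magnesium bromide, C=C([Mg]Br)[Si](C)(C)C; chlorotrimethylsilane, C[Si](C)(C)Cl
Why: Copper-catalysed, Me3SiCl-accelerated conjugate addition; the alkenyl group should add anti to the neighbouring side chain and the acetate on the same face, setting the bridge-carbon stereocentre, and the enolate is trapped regiospecifically.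

**Step 8**
Reactants: 10 enol silane
Product: 12 acetoxy δ-lactone, via aldehyde acid 11 (not isolated)
Conditions: O3, CH2Cl2, −78 °C (Sudan Red 7B end point); Me2S; H2O; then Ac2O, pyridine, 4-(dimethylamino)pyridine (cat.), 0 °C
Reagents that add atoms: ozone, [O-][O+]=O; acetic anhydride, CC(=O)OC(C)=O
Why: Ozonolysis (Criegee mechanism) of the electron-rich silyl enol ether should outrun attack on the vinylsilane and gives aldehyde and acid at defined carbons; acetylation of the cyclic pseudo-acid closes the δ-lactone ring of the target.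

**Step 9**
Reactants: 12 acetoxy δ-lactone
Product: 14 bicyclic vinylsilane, via hydroxy acetoxy lactone 13 (not isolated)
Conditions: HF·pyridine, THF, 0 °C → rt; then BF3·OEt2 (cat.), CH2Cl2, −20 °C
Reagents that add atoms: none
Why: Desilylation, then Lewis-acid ionisation of the anomeric acetate and 5-exo capture of the oxocarbenium ion by the freed hydroxyl (intramolecular transacetalisation) close the tetrahydrofuran ring; the acetal carbon can only take the configuration that the bridged bicycle allows.

**Step 10**
Reactants: 14 bicyclic vinylsilane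
Product: 15 bicyclic 2-iodoalkene
Conditions: N-iodosuccinimide, MeCN/ClCH2CN, 0 °C; aqueous work-up
Reagents that add atoms: N-iodosuccinimide, O=C1CCC(=O)N1I
Why: ipso-Iododesilylation of the vinylsilane (electrophilic substitution at the silicon-bearing carbon) gives the coupling handle without touching a stereocentre.

**Step 11**
Reactants: 16 3-methylcyclohex-2-en-1-one
Product: 17 3,3-dimethylcyclohexenyl silyl ether
Conditions: MeMgBr, CuI (5 mol%), Me3SiCl, THF, −40 → 0 °C
Reagents that add atoms: methylmagnesium bromide, C[Mg]Br; chlorotrimethylsilane, C[Si](C)(C)Cl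
Why: Copper-catalysed conjugate addition with in situ silylation gives the gem-dimethyl group and the regiodefined enol silane.

**Step 12**
Reactants: 17 3,3-dimethylcyclohexenyl silyl ether
Product: 18 siloxycyclopropane
Conditions: Et2Zn, CH2I2, CH2Cl2, 0 °C → rt
Reagents that add atoms: diiodomethane, ICI
Why: Simmons–Smith cyclopropanation (Furukawa conditions) of the electron-rich enol ether.

**Step 13**
Reactants: 18 siloxycyclopropane
Product: 20 4,4-dimethylcyclohept-2-en-1-one, via β-chloro ketone 19 (not isolated)
Conditions: FeCl3, DMF, 0 °C → rt; then NaOAc, MeOH, reflux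
Reagents that add atoms: none
Why: Saegusa-type oxidative ring expansion: iron trichloride opens the siloxycyclopropane to the ring-enlarged β-chloro ketone, and E1cB loss of HCl gives the cycloheptenone.

**Step 14**
Reactants: 20 4,4-dimethylcyclohept-2-en-1-one
Product: 22 vinyl-substituted enol triflate, via enol silane 21 (not isolated)
Conditions: CH2=CHMgBr/ZnCl2, Me3SiCl, [RhCl((S)-BINAP)]2 (3 mol%), THF, 20 °C; then CsF, PhNTf2, DME, rt
Reagents that add atoms: vinylmagnesium bromide, C=C[Mg]Br; N-phenylbis(trifluoromethanesulfonimide), O=S(=O)(N(c1ccccc1)S(=O)(=O)C(F)(F)F)C(F)(F)F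
Why: Rhodium/BINAP-catalysed asymmetric 1,4-addition (aprotic organozinc variant of the Hayashi–Miyaura reaction) should set the vinyl-bearing stereocentre by catalyst control ((S)-BINAP chosen by analogy with cyclic enones, to be verified) and give the regiodefined enol silane, which fluoride-induced triflation converts to the triflate.

**Step 15**
Reactants: 22 enol triflate
Product: 23 allylic alcohol
Conditions: Bu3SnCH2OH, Pd(PPh3)4 (5 mol%), LiCl, dioxane, 100 °C
Reagents that add atoms: (tributylstannyl)methanol, CCCC[Sn](CCCC)(CCCC)CO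
Why: Stille coupling of the enol triflate installs the hydroxymethyl group with the ring alkene fixed in place.

**Step 16**
Reactants: 23 allylic alcohol
Product: 25 allyl phenyl sulfone, via allylic mesylate 24 (not isolated)
Conditions: MsCl, Et3N, CH2Cl2, −20 °C; then PhSO2Na, DMF, rt
Reagents that add atoms: sodium benzenesulfinate, [Na+].[O-]S(=O)c1ccccc1
Why: Mesylation and SN2 S-alkylation of sulfinate at the primary allylic carbon give the radical leaving group.

**Step 17**
Reactants: 25 allyl phenyl sulfone; 15 bicyclic 2-iodoalkene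
Product: 27 diene sulfone, via B-alkyl-9-BBN 26 (not isolated)
Conditions: 9-BBN, THF, 0 °C → rt; then 15, PdCl2(dppf) (5 mol%), AsPh3, aq. K3PO4, DMF, rt
Reagents that add atoms: none
Why: Anti-Markovnikov hydroboration of the monosubstituted alkene (the trisubstituted ring alkene is too hindered) and B-alkyl Suzuki–Miyaura coupling join the fragments as a 1,1-disubstituted alkene; no stereocentre is formed.

**Step 18**
Reactants: 27 diene sulfone
Product: 28 target
Conditions: Fe(acac)3 (30 mol%), PhSiH2(OiPr), THF, 0 °C → rt
Reagents that add atoms: none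
Why: Proposed new method: hydrogen-atom transfer from an iron hydride to the CH2 end of the 1,1-disubstituted alkene creates the methyl group and a tertiary radical at the future quaternary carbon; this radical attacks the ring CH= carbon of the cycloheptenylmethyl sulfone, and β-scission of the C–S bond expels PhSO2• and unveils the exocyclic methylene (intramolecular SH2′), the sulfonyl radical being reduced to sulfinate so that iron turns over. The closest known reaction types are iron-hydride (Mukaiyama-type) reductive radical cyclisation of alkenes onto Michael acceptors and radical allylation with allyl sulfones; their merger on a tethered, unactivated allyl sulfone is the new element. The only ring closed is the cyclopentane, by 5-exo-trig closure; the 6-endo mode is disfavoured because the sulfonylmethyl-bearing carbon is fully substituted. The new ring-fusion CH must be cis to the existing ring-fusion hydrogen, because the two-carbon tether on that stereocentre can reach the adjacent alkene carbon only from its own face; the quaternary centre should be set by a transition state that places the bulky dioxabicyclic group on the convex face, anti to the seven-membered ring, leaving the new methyl syn to the methylene-bearing carbon. The step needs chemoselective hydrogen-atom transfer to the 1,1-disubstituted alkene over the trisubstituted ring alkene (secured by lower substitution and the deactivating allylic sulfone) and survival of the product alkene (secured by limiting silane and low temperature).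

**Compound list**

1 | (1R,5S)-2-oxabicyclo[3.3.0]oct-6-en-3-one (cis-fused) | O=C1O[C@@H]2CC=C[C@@H]2C1 | starting material
2 | lithium enolate of 1 | [Li+].[O-]C1=C[C@H]2C=CC[C@H]2O1 | intermediate
3 | 4-hydroxy derivative of 1, OH exo (cis to H-5) | O=C1O[C@@H]2CC=C[C@@H]2[C@H]1O | intermediate
4 | tert-butyldimethylsilyl ether of 3 | O=C1O[C@@H]2CC=C[C@@H]2[C@H]1O[Si](C)(C)C(C)(C)C | intermediate
5 | 8-hydroxy derivative of 4, OH exo | O=C1O[C@@H]2[C@@H](O)C=C[C@@H]2[C@H]1O[Si](C)(C)C(C)(C)C | intermediate
6 | lithium 2-silyloxy-2-(4,5-dihydroxycyclopent-2-enyl)acetate (ring-opened 5) | [Li+].[O-]C(=O)[C@H](O[Si](C)(C)C(C)(C)C)[C@H]1C=C[C@H](O)[C@H]1O | intermediate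
7 | methyl ester of 6 (side chain cis to the adjacent OH, trans to the allylic OH) | COC(=O)[C@H](O[Si](C)(C)C(C)(C)C)[C@H]1C=C[C@H](O)[C@H]1O | intermediate
8 | methyl 2-silyloxy-2-(5-hydroxy-4-oxocyclopent-2-enyl)acetate (OH cis to side chain) | COC(=O)[C@H](O[Si](C)(C)C(C)(C)C)[C@H]1C=CC(=O)[C@H]1O | intermediate
9 | acetate of 8 | COC(=O)[C@H](O[Si](C)(C)C(C)(C)C)[C@H]1C=CC(=O)[C@H]1OC(C)=O | intermediate
10 | trimethylsilyl enol ether carrying the 1-(trimethylsilyl)vinyl group trans to the side chain | COC(=O)[C@H](O[Si](C)(C)C(C)(C)C)[C@H]1[C@H](C(=C)[Si](C)(C)C)C=C(O[Si](C)(C)C)[C@H]1OC(C)=O | intermediate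
11 | open-chain aldehyde acid from ring cleavage of 10 | COC(=O)[C@H](O[Si](C)(C)C(C)(C)C)[C@@H]([C@H](C(=C)[Si](C)(C)C)C=O)[C@H](OC(C)=O)C(=O)O | intermediate
12 | 3,6-diacetoxy-tetrahydropyran-2-one (pseudo-acid acetate of 11; anomeric mixture) | CC(=O)OC1OC(=O)[C@@H](OC(C)=O)[C@@H]([C@@H](O[Si](C)(C)C(C)(C)C)C(=O)OC)[C@@H]1C(=C)[Si](C)(C)C | intermediate
13 | desilylated 12 (free α-hydroxy ester) | CC(=O)OC1OC(=O)[C@@H](OC(C)=O)[C@@H]([C@@H](O)C(=O)OC)[C@@H]1C(=C)[Si](C)(C)C | intermediate
14 | methyl 4-acetoxy-3-oxo-8-[1-(trimethylsilyl)vinyl]-2,7-dioxabicyclo[3.2.1]octane-6-carboxylate (configuration as in the target) | C=C([Si](C)(C)C)[C@@H]1[C@@H]2OC(=O)[C@@H](OC(C)=O)[C@H]1[C@H](C(=O)OC)O2 | intermediate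
15 | methyl 4-acetoxy-8-(1-iodovinyl)-3-oxo-2,7-dioxabicyclo[3.2.1]octane-6-carboxylate | C=C(I)[C@@H]1[C@@H]2OC(=O)[C@@H](OC(C)=O)[C@H]1[C@H](C(=O)OC)O2 | intermediate
16 | 3-methylcyclohex-2-en-1-one | CC1=CC(=O)CCC1 | starting material
17 | 3,3-dimethyl-1-(trimethylsilyloxy)cyclohexene | CC1(C)CCCC(O[Si](C)(C)C)=C1 | intermediate
18 | 5,5-dimethyl-1-(trimethylsilyloxy)bicyclo[4.1.0]heptane (racemic) | CC1(C)CCCC2(O[Si](C)(C)C)CC12 | intermediate
19 | 3-chloro-4,4-dimethylcycloheptan-1-one (racemic) | CC1(C)CCCC(=O)CC1Cl | intermediate
20 | 4,4-dimethylcyclohept-2-en-1-one | CC1(C)CCCC(=O)C=C1 | intermediate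
21 | 4,4-dimethyl-3-vinylcyclohept-1-enyl trimethylsilyl ether (single enantiomer) | C=C[C@@H]1C=C(O[Si](C)(C)C)CCCC1(C)C | intermediate
22 | 4,4-dimethyl-3-vinylcyclohept-1-enyl trifluoromethanesulfonate | C=C[C@@H]1C=C(OS(=O)(=O)C(F)(F)F)CCCC1(C)C | intermediate
23 | (4,4-dimethyl-3-vinylcyclohept-1-enyl)methanol | C=C[C@@H]1C=C(CO)CCCC1(C)C | intermediate
24 | methanesulfonate of 23 | C=C[C@@H]1C=C(COS(C)(=O)=O)CCCC1(C)C | intermediate
25 | [(4,4-dimethyl-3-vinylcyclohept-1-enyl)methyl] phenyl sulfone | O=S(=O)(CC1=C[C@@H](C=C)C(C)(C)CCC1)c1ccccc1 | intermediate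
26 | B-alkyl-9-BBN from hydroboration of the vinyl group of 25 | O=S(=O)(CC1=C[C@@H](CCB2C3CCCC2CCC3)C(C)(C)CCC1)c1ccccc1 | intermediate
27 | diene sulfone: bicycle 15 joined through a C(=CH2)–CH2–CH2 link to the cycloheptenylmethyl sulfone | C=C(CC[C@@H]1C=C(CS(=O)(=O)c2ccccc2)CCCC1(C)C)[C@@H]3[C@@H]4OC(=O)[C@@H](OC(C)=O)[C@H]3[C@H](C(=O)OC)O4 | intermediate
28 | methyl 4-acetoxy-3-oxo-8-(1,4,4-trimethyl-8-methylidene-decahydroazulen-1-yl)-2,7-dioxabicyclo[3.2.1]octane-6-carboxylate, cis-fused, configuration as given | C=C1CCCC(C)(C)[C@@H]2CC[C@@](C)([C@@H]3[C@@H]4OC(=O)[C@@H](OC(C)=O)[C@H]3[C@H](C(=O)OC)O4)[C@H]12 | target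

**Step count and risks**

Total step count: 18. Longest linear sequence: 12 steps (steps 1–10, 17, 18).

Steps most likely to fail:

1. Step 18 (Proposed new method). The tertiary radical may be reduced before it cyclises, or the exocyclic alkene of the product may re-enter the hydride cycle and be reduced or isomerised. Fallback with known chemistry, setting out from 27 and returning at 28: Mukaiyama hydration of the 1,1-disubstituted alkene (Mn(dpm)3, PhSiH3, O2, then PPh3) gives the tertiary alcohol F1 as an epimer mixture, which is harmless because both epimers give the same radical. Acylation with chloro N-phthalimidoyl oxalate gives the tert-alkyl N-phthalimidoyl oxalate F2. Visible-light photoredox fragmentation (Ru(bpy)3(PF6)2, Hantzsch ester, blue light) generates the same tertiary radical with no metal hydride present; 5-exo cyclisation and loss of sulfinate should then give 28.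

2. Step 14. Enantioselectivity may be insufficient on the hindered β-carbon, or the enol silane may be protonated so that the alkene regiochemistry is lost. Fallback, setting out from 20 and returning at 25: racemic copper-catalysed conjugate addition of CH2=CHMgBr with Me3SiCl gives the racemic enol silane F3. The same sequence as steps 14–16 then gives the racemic enol triflate F4, the racemic allylic alcohol F5, the racemic mesylate F6 and the racemic sulfone F7. F7 is resolved by preparative chromatography on a chiral stationary phase to give 25.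

3. Step 17. The aqueous base may open the acylal lactone or cleave the acetate, and the alkylborane may protodeboronate. Fallback, setting out from 26 and returning at 27: iodinolysis of 26 (I2, NaOMe) gives the primary iodide F8, zinc insertion (Zn, LiCl, THF) gives the alkylzinc iodide F9, and base-free Negishi coupling with 15 (Pd(OAc)2/SPhos, THF, rt) gives 27.

**Further compounds**

F1 | step 18 | tertiary alcohol from hydration of 27 (epimer mixture at the carbinol) | CC(O)(CC[C@@H]1C=C(CS(=O)(=O)c2ccccc2)CCCC1(C)C)[C@@H]3[C@@H]4OC(=O)[C@@H](OC(C)=O)[C@H]3[C@H](C(=O)OC)O4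
F2 | step 18 | N-phthalimidoyl oxalate of F1 | CC(OC(=O)C(=O)ON5C(=O)c6ccccc6C5=O)(CC[C@@H]1C=C(CS(=O)(=O)c2ccccc2)CCCC1(C)C)[C@@H]3[C@@H]4OC(=O)[C@@H](OC(C)=O)[C@H]3[C@H](C(=O)OC)O4
F3 | step 14 | racemic 4,4-dimethyl-3-vinylcyclohept-1-enyl trimethylsilyl ether | C=CC1C=C(O[Si](C)(C)C)CCCC1(C)C
F4 | step 14 | racemic 4,4-dimethyl-3-vinylcyclohept-1-enyl trifluoromethanesulfonate | C=CC1C=C(OS(=O)(=O)C(F)(F)F)CCCC1(C)C
F5 | step 14 | racemic (4,4-dimethyl-3-vinylcyclohept-1-enyl)methanol | C=CC1C=C(CO)CCCC1(C)C
F6 | step 14 | racemic methanesulfonate of F5 | C=CC1C=C(COS(C)(=O)=O)CCCC1(C)C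
F7 | step 14 | racemic [(4,4-dimethyl-3-vinylcyclohept-1-enyl)methyl] phenyl sulfone | O=S(=O)(CC1=CC(C=C)C(C)(C)CCC1)c1ccccc1
F8 | step 17 | primary iodide from iodinolysis of 26 | O=S(=O)(CC1=C[C@@H](CCI)C(C)(C)CCC1)c1ccccc1
F9 | step 17 | alkylzinc iodide from F8 | O=S(=O)(CC1=C[C@@H](CC[Zn]I)C(C)(C)CCC1)c1ccccc1
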